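The readings are calculated with made-up constants.

The vessel holds 0.600 M of partner, and a whole charge of 0.30 M of substrate runs in steadily over 4.0 min. Partner adds to substrate to give first product, and first product goes on to bis adduct and triple product.

| flask | substrate | partner | remark | time |
|---|---|---|---|---|
| Monday's | 0.20 M (fed, over 4.0 min) | 0.60 M | run made earlier |  |
| Friday's | 0.45 M (fed, over 4.0 min) | 0.60 M | run made earlier |  |
| Tuesday's | 0.30 M (fed, over 4.0 min) | 0.90 M | run made earlier |  |
| flask | 0.30 M (fed, over 4.0 min) | 0.600 M |  | 4.0 min |

| run | time / min | substrate / % | first product / % |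
|---|---|---|---|
| Monday's | 0.250 | 1.8 | 0 |
| Monday's | 0.833 | 4.1 | 2.8 |
| Monday's | 1.33 | 8.4 | 2.0 |
| Monday's | 2.50 | 26.2 | 3.7 |
| Monday's | 3.00 | 38.9 | 6.6 |
| Friday's | 0.250 | 3.0 | 0 |
| Friday's | 0.833 | 6.4 | 2.6 |
| Friday's | 1.33 | 10.2 | 2.0 |
| Friday's | 2.50 | 36.2 | 4.0 |
| Friday's | 3.00 | 50.2 | 4.8 |
| Tuesday's | 0.250 | 0 | 0 |
| Tuesday's | 0.500 | 1.5 | 0.2 |
| Tuesday's | 0.833 | 2.3 | 0.8 |
| Tuesday's | 1.50 | 7.5 | 4.5 |
| Tuesday's | 3.00 | 38.0 | 5.7 |

(standard deviation of a reading: 1 percentage point)

* amount of substrate at 4.0 min, in percent of the substrate charged
* amount of first product at 4.0 min, in percent of the substrate charged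
* amount of bis adduct at 4.0 min, in percent of the substrate charged
* amount of triple product at 4.0 min, in percent of the substrate charged

- percentages count the whole charge, also what has not yet gone in

Two chemists stand at the board. The first reckons by the charge: the flask has 2.00 partner per substrate, enough to bring the substrate to bis adduct, so he expects substrate to be taken up as it enters. Monday's run seems to agree, since at 0.833 min 20.8% of the charge had gone in and the substrate reading was 4.1%.

The second reckons by the clock and looks at the later readings. She takes the time of a reading and subtracts the dosing time multiplied by the substrate fraction. This gives the swallowed time, the minutes of feed the flask has taken up. If uptake has stopped, this number stands still, and Monday's run gives 1.45 min at 2.50 min and 1.44 min at 3.00 min. So there is a crossing: before it the flask takes up feed, and past it substrate piles up.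

Friday's heavier charge reads less at 3.00 min, 0.992 min, and Tuesday's run, with 0.90 M of partner, reads 1.48 min at 3.00 min. In her view the partner's power ends on a clock of its own, with substrate still coming in.

My own reckoning follows hers. Interpolating in a straight line between Monday's and Friday's charges, at the same partner, gives this flask a swallowed time of 1.26 min, so 68.4% of the substrate stands at the end of the feed, a reading-based figure.

The forecast, reached by its own fit and on the clock side, gives 69% substrate, 6% first product, 15% bis adduct and 10% triple product, adding of the last two that “data do not resolve the split”.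

The flask gives 68.8% substrate, 5.64% first product, 22.5% bis adduct and 2.97% triple product.

    substrate + partner → first product (k = 0.453 M⁻¹ s⁻¹)
    partner + bis adduct ⇌ triple product (K = 35.5 M⁻¹, k = 0.0223 M⁻¹ s⁻¹)
    partner → decomposed reagent (k = 0.0197 s⁻¹)
    2 substrate → homo dimer (k = 3.91 × 10⁻⁵ M⁻¹ s⁻¹)
    partner + first product → bis adduct (k = 0.965 M⁻¹ s⁻¹)

This flask's substrate puts its swallowed time at 1.25 min, against 1.26 min reckoned, and partner is the limiting reagent, at 0.00743% of its charge. The slow addition of substrate is the main reason that bis adduct stands at 22.5%: the same flask without it gives 74.5%. The charge view keeps the time before the crossing, as in Monday's reading at 0.833 min; the neighbour flask with 0.12 M of substrate and the same partner swallows 1.71 min and ends at 57.3% substrate.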